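## Retrosynthetic overview

1. The target is an L-threonine-derived 3-acyltetramic acid (ring C) on a trans-decalin (ring A cyclohexane, ring B cyclohexene). The last C–C bond, acyl carbon to C3 of ring C, is made by a light-driven 1,3-acyl shift of the 4-O-acyl tetramate.
2. Rings A and B are closed together by an endo intramolecular Diels–Alder reaction of an (E)-2-methylenal with an all-E tetraene (bonds C3–C8 and C2–C11 of the chain).
3. The ring-A methyl group of the target is axial, which a methyl-only tether does not deliver. A temporary aroyloxy group at C4, anti to the methyl, steers the cycloaddition by A(1,3) strain and is then removed by photoinduced electron transfer.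
4. The C4–O centre is relayed from the methyl centre of (R)-citronellic acid through a cis-δ-lactone (singlet-oxygen ene reaction, then allyl-cation lactonisation). Lactol plus trienyl ylide gives the tetraene.
5. Ring order: temporary lactone ring, then rings A and B in one step, then ring C (made separately from Boc-Thr(tBu)-OH) attached last.

Assumption: the three starting materials are bought as single stereoisomers (the trienal all-E), and acyclic intermediates are numbered C1 (future acyl carbon) to C16 (terminal methyl).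

## Route

Step 1
Reactants: 1 (R)-citronellic acid [(3R)-3,7-dimethyloct-6-enoic acid]
Product: 4 (4R,6R)-4-methyl-6-(2-methylprop-1-en-1-yl)oxan-2-one, via hydroperoxy acid 2 (not isolated), via hydroxy acid 3 (not isolated)
Conditions: O2, tetraphenylporphyrin (0.1 mol %), hν (white LED), CH2Cl2, 0 °C; then Me2S, rt; then TsOH·H2O (5 mol %), CH2Cl2, rt; NaHCO3 wash
Reagents that add atoms: none
Why: The Schenck ene reaction of singlet oxygen gives the tertiary allylic hydroperoxide (its secondary regioisomer is washed out later as a hydroxy acid), and after reduction the acid ionises the tertiary allylic alcohol to an allyl cation that the carboxyl group captures reversibly, so the new C–O stereocentre is set under thermodynamic control cis to the bought methyl centre (both groups pseudo-equatorial, as in the rose oxide process).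

Step 2
Reactants: 4 (4R,6R)-4-methyl-6-(2-methylprop-1-en-1-yl)oxan-2-one
Product: 6 ethyl (2E)-2-methyl-3-[(2R,4R)-4-methyl-6-oxooxan-2-yl]prop-2-enoate, via lactone aldehyde 5 (not isolated)
Conditions: O3, CH2Cl2, −78 °C; Me2S, −78 °C to rt; then Ph3P=C(Me)CO2Et, CH2Cl2, rt
Reagents that add atoms: ethyl 2-(triphenylphosphoranylidene)propanoate, CCOC(=O)C(C)=P(c1ccccc1)(c1ccccc1)c1ccccc1
Why: Ozonolysis cleaves the only alkene, and the stabilised Wittig ylide converts the α-acyloxy aldehyde under neutral conditions into the (E)-2-methyl enoate without touching the lactone or the adjacent stereocentre.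

Step 3
Reactants: 6 ethyl (2E)-2-methyl-3-[(2R,4R)-4-methyl-6-oxooxan-2-yl]prop-2-enoate
Product: 7 (2E)-3-[(2R,4R)-6-hydroxy-4-methyloxan-2-yl]-2-methylprop-2-en-1-ol (lactol, both anomers)
Conditions: i-Bu2AlH (3.5 equiv), CH2Cl2, −78 °C; aq. KNaC4H4O6
Reagents that add atoms: none
Why: Hydride reduction with i-Bu2AlH at −78 °C stops the lactone at the lactol (stable aluminium hemiacetal) and takes the conjugated ester to the allylic alcohol, with no stereocentre touched.

Step 4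
Reactants: 8 (2E,4E,6E)-octa-2,4,6-trienal
Product: 9 (2E,4E,6E)-octa-2,4,6-trien-1-ol
Conditions: NaBH4, MeOH, 0 °C
Reagents that add atoms: none
Why: Borohydride 1,2-reduction of the conjugated aldehyde gives the allylic alcohol with the alkene geometry unchanged.

Step 5
Reactants: 9 (2E,4E,6E)-octa-2,4,6-trien-1-ol
Product: 10 [(2E,4E,6E)-octa-2,4,6-trien-1-yl]triphenylphosphonium bromide
Conditions: Ph3P·HBr, MeOH, rt, dark
Reagents that add atoms: triphenylphosphine hydrobromide, Br.c1ccc(cc1)P(c1ccccc1)c1ccccc1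
Why: Protonation of the allylic alcohol and capture of the resulting trienyl cation at its terminus by PPh3 gives the fully conjugated all-E salt, the standard preparation of polyenyl phosphonium salts.

Step 6
Reactants: 7 (2E)-3-[(2R,4R)-6-hydroxy-4-methyloxan-2-yl]-2-methylprop-2-en-1-ol; 10 [(2E,4E,6E)-octa-2,4,6-trien-1-yl]triphenylphosphonium bromide
Product: 13 (2E,4R,6S,8E,10E,12E,14E)-2,6-dimethylhexadeca-2,8,10,12,14-pentaene-1,4-diol, via ylide 11 (not isolated), via 8Z pentaene diol 12 (not isolated)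
Conditions: 10 (3.2 equiv), n-BuLi (3.1 equiv), THF, −78 to 0 °C; then 7, −78 °C to rt; then I2 (2 mol %), CH2Cl2, rt, daylight
Reagents that add atoms: none
Why: Wittig olefination of the open hydroxy-aldehyde form of the lactol makes the C8=C9 bond (excess ylide serves as base for the two hydroxyl groups), and iodine-catalysed equilibration converts the E/Z mixture expected from a semi-stabilised ylide into the all-E pentaene without touching either stereocentre.

Step 7
Reactants: 13 (2E,4R,6S,8E,10E,12E,14E)-2,6-dimethylhexadeca-2,8,10,12,14-pentaene-1,4-diol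
Product: 14 (2E,4R,6S,8E,10E,12E,14E)-4-hydroxy-2,6-dimethylhexadeca-2,8,10,12,14-pentaenal
Conditions: TEMPO (10 mol %), PhI(OAc)2 (1.1 equiv), CH2Cl2, rt
Reagents that add atoms: none
Why: The oxoammonium oxidation (TEMPO/PhI(OAc)2) takes the unhindered primary allylic alcohol much faster than the secondary one and leaves the polyene alone.

Step 8
Reactants: 14 (2E,4R,6S,8E,10E,12E,14E)-4-hydroxy-2,6-dimethylhexadeca-2,8,10,12,14-pentaenal
Product: 15 (2E,4R,6S,8E,10E,12E,14E)-2,6-dimethyl-1-oxohexadeca-2,8,10,12,14-pentaen-4-yl 3-(trifluoromethyl)benzoate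
Conditions: 3-(CF3)C6H4COCl (1.2 equiv), pyridine, DMAP (5 mol %), CH2Cl2, 0 °C
Reagents that add atoms: 3-(trifluoromethyl)benzoyl chloride, O=C(Cl)c1cccc(c1)C(F)(F)F
Why: Acylation of the secondary alcohol with retention installs a group that is both a large allylic director for the cycloaddition and the handle for its own later reductive removal, and it prevents hemiacetal formation with the aldehyde after ring closure.

Step 9
Reactants: 15 (2E,4R,6S,8E,10E,12E,14E)-2,6-dimethyl-1-oxohexadeca-2,8,10,12,14-pentaen-4-yl 3-(trifluoromethyl)benzoate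
Product: 16 (1S,2S,4aR,6S,8R,8aS)-1,6-dimethyl-2-[(1E,3E)-penta-1,3-dien-1-yl]-8-{[3-(trifluoromethyl)benzoyl]oxy}-1,2,4a,5,6,7,8,8a-octahydronaphthalene-1-carbaldehyde
Conditions: Me2AlCl (30 mol %), CH2Cl2, −78 to −20 °C
Reagents that add atoms: none
Why: This is a Lewis-acid-catalysed intramolecular Diels–Alder reaction through the endo (CHO inside) chair transition state, in which A(1,3) strain between the 2-methyl group and C4 puts the C4 hydrogen in the alkene plane and the aroyloxy group equatorial, so the diene adds to the face that makes the ring-A methyl axial and the quaternary carbon, both ring-fusion carbons and the dienyl-bearing carbon are set from the two relayed centres.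

Step 10
Reactants: 16 (1S,2S,4aR,6S,8R,8aS)-1,6-dimethyl-2-[(1E,3E)-penta-1,3-dien-1-yl]-8-{[3-(trifluoromethyl)benzoyl]oxy}-1,2,4a,5,6,7,8,8a-octahydronaphthalene-1-carbaldehyde
Product: 17 (1S,2S,4aR,6S,8R,8aS)-1,6-dimethyl-2-[(1E,3E)-penta-1,3-dien-1-yl]-8-{[3-(trifluoromethyl)benzoyl]oxy}-1,2,4a,5,6,7,8,8a-octahydronaphthalene-1-carboxylic acid
Conditions: NaClO2, NaH2PO4, 2-methylbut-2-ene, t-BuOH/H2O, 0 °C to rt
Reagents that add atoms: sodium chlorite NaClO2, [Na+].[O-]Cl=O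
Why: The Pinnick oxidation converts the hindered α-quaternary aldehyde to the acid under mild conditions while the scavenger protects the alkenes from HOCl.

Step 11
Reactants: 17 (1S,2S,4aR,6S,8R,8aS)-1,6-dimethyl-2-[(1E,3E)-penta-1,3-dien-1-yl]-8-{[3-(trifluoromethyl)benzoyl]oxy}-1,2,4a,5,6,7,8,8a-octahydronaphthalene-1-carboxylic acid
Product: 18 (1R,2S,4aR,6R,8aS)-1,6-dimethyl-2-[(1E,3E)-penta-1,3-dien-1-yl]-1,2,4a,5,6,7,8,8a-octahydronaphthalene-1-carboxylic acid
Conditions: 9-methylcarbazole (30 mol %), hν (λ > 300 nm, Pyrex), i-PrOH/H2O (10:1), degassed, rt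
Reagents that add atoms: none
Why: In this Saito-type photodeoxygenation, electron transfer from excited 9-methylcarbazole to the electron-poor benzoate gives a radical anion that fragments to the carboxylate and the secondary ring radical, which takes a hydrogen atom from 2-propanol, so the relay carbon becomes CH2 while the diene, which does not absorb above 300 nm, is left alone.

Step 12
Reactants: 19 N-(tert-butoxycarbonyl)-O-tert-butyl-L-threonine
Product: 21 tert-butyl (2S)-2-[(1R)-1-tert-butoxyethyl]-3-hydroxy-5-oxo-2,5-dihydro-1H-pyrrole-1-carboxylate, via acyl Meldrum's acid 20 (not isolated)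
Conditions: Meldrum's acid, EDC·HCl, DMAP, CH2Cl2, 0 °C to rt; KHSO4 wash; then EtOAc, reflux
Reagents that add atoms: Meldrum's acid (2,2-dimethyl-1,3-dioxane-4,6-dione), CC1(C)OC(=O)CC(=O)O1
Why: In the Jouin tetramic acid synthesis, C-acylation of Meldrum's acid is followed by thermal loss of acetone and CO2 and ring closure on the carbamate nitrogen, conditions known to preserve both threonine stereocentres.

Step 13
Reactants: 18 (1R,2S,4aR,6R,8aS)-1,6-dimethyl-2-[(1E,3E)-penta-1,3-dien-1-yl]-1,2,4a,5,6,7,8,8a-octahydronaphthalene-1-carboxylic acid; 21 tert-butyl (2S)-2-[(1R)-1-tert-butoxyethyl]-3-hydroxy-5-oxo-2,5-dihydro-1H-pyrrole-1-carboxylate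
Product: 23 (2S)-1-(tert-butoxycarbonyl)-2-[(1R)-1-tert-butoxyethyl]-5-oxo-2,5-dihydro-1H-pyrrol-3-yl (1R,2S,4aR,6R,8aS)-1,6-dimethyl-2-[(1E,3E)-penta-1,3-dien-1-yl]-1,2,4a,5,6,7,8,8a-octahydronaphthalene-1-carboxylate, via acid chloride 22 (not isolated)
Conditions: 1-chloro-N,N,2-trimethylprop-1-en-1-amine, CH2Cl2, 0 °C; then 21, Et3N, −20 °C
Reagents that add atoms: none
Why: The neutral chloroenamine converts the α-quaternary acid (which cannot form a ketene) into its chloride, and this acylates the acidic enol oxygen of the tetramic acid kinetically (O-acylation of a vinylogous acid).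

Step 14
Reactants: 23 (2S)-1-(tert-butoxycarbonyl)-2-[(1R)-1-tert-butoxyethyl]-5-oxo-2,5-dihydro-1H-pyrrol-3-yl (1R,2S,4aR,6R,8aS)-1,6-dimethyl-2-[(1E,3E)-penta-1,3-dien-1-yl]-1,2,4a,5,6,7,8,8a-octahydronaphthalene-1-carboxylate
Product: 24 tert-butyl (5S)-5-[(1R)-1-tert-butoxyethyl]-3-{[(1R,2S,4aR,6R,8aS)-1,6-dimethyl-2-[(1E,3E)-penta-1,3-dien-1-yl]-1,2,4a,5,6,7,8,8a-octahydronaphthalen-1-yl]carbonyl}-4-hydroxy-2-oxo-2,5-dihydro-1H-pyrrole-1-carboxylate
Conditions: hν (254 nm, quartz flow cell, short residence time), MeCN, degassed, 0 °C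
Reagents that add atoms: none
Why: Proposed new method: excitation of the 4-acyloxy-3-pyrrolin-2-one (a vinylogous mixed anhydride) should cleave the O–acyl bond homolytically to a caged acyl radical and β-dicarbonyl radical pair that recombines at C3, where most of the spin density sits, faster than the tertiary acyl radical loses CO, so the hindered acyl–C3 bond that nucleophilic acyl-transfer catalysts form poorly is made without base and without touching a stereocentre; the closest known reactions are the photo-Fries 1,3-acyl shift of enol esters and of 3-acyloxycyclohex-2-enones to 2-acylcyclohexane-1,3-diones, which has not been shown for tetramic acid enol esters.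

Step 15
Reactants: 24 tert-butyl (5S)-5-[(1R)-1-tert-butoxyethyl]-3-{[(1R,2S,4aR,6R,8aS)-1,6-dimethyl-2-[(1E,3E)-penta-1,3-dien-1-yl]-1,2,4a,5,6,7,8,8a-octahydronaphthalen-1-yl]carbonyl}-4-hydroxy-2-oxo-2,5-dihydro-1H-pyrrole-1-carboxylate
Product: 25 (5S)-3-{[(1R,2S,4aR,6R,8aS)-1,6-dimethyl-2-[(1E,3E)-penta-1,3-dien-1-yl]-1,2,4a,5,6,7,8,8a-octahydronaphthalen-1-yl]carbonyl}-4-hydroxy-5-[(1R)-1-hydroxyethyl]-1,5-dihydro-2H-pyrrol-2-one (CNP0298257.2)
Conditions: TFA/CH2Cl2 (1:1), 0 °C to rt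
Reagents that add atoms: none
Why: Acidolysis removes the Boc group and the tert-butyl ether together (isobutene and CO2 are lost) under conditions that 3-acyltetramic acids tolerate, with retention at both threonine-derived centres.

## Compound list

1 | (R)-citronellic acid, (3R)-3,7-dimethyloct-6-enoic acid | C[C@H](CCC=C(C)C)CC(=O)O | starting material
2 | (3R,5E)-7-hydroperoxy-3,7-dimethyloct-5-enoic acid | CC(C)(OO)/C=C/C[C@@H](C)CC(=O)O | intermediate (not isolated)
3 | (3R,5E)-7-hydroxy-3,7-dimethyloct-5-enoic acid | CC(C)(O)/C=C/C[C@@H](C)CC(=O)O | intermediate (not isolated)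
4 | (4R,6R)-4-methyl-6-(2-methylprop-1-en-1-yl)oxan-2-one (cis) | CC(C)=C[C@H]1C[C@@H](C)CC(=O)O1 | intermediate
5 | (2R,4R)-4-methyl-6-oxooxane-2-carbaldehyde | O=C[C@H]1C[C@@H](C)CC(=O)O1 | intermediate (not isolated)
6 | ethyl (2E)-2-methyl-3-[(2R,4R)-4-methyl-6-oxooxan-2-yl]prop-2-enoate | CCOC(=O)/C(C)=C/[C@H]1C[C@@H](C)CC(=O)O1 | intermediate
7 | (2E)-3-[(2R,4R)-6-hydroxy-4-methyloxan-2-yl]-2-methylprop-2-en-1-ol (both anomers) | OC/C(C)=C/[C@H]1C[C@@H](C)CC(O)O1 | intermediate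
8 | (2E,4E,6E)-octa-2,4,6-trienal | C/C=C/C=C/C=C/C=O | starting material
9 | (2E,4E,6E)-octa-2,4,6-trien-1-ol | C/C=C/C=C/C=C/CO | intermediate
10 | [(2E,4E,6E)-octa-2,4,6-trien-1-yl]triphenylphosphonium bromide | C/C=C/C=C/C=C/C[P+](c1ccccc1)(c1ccccc1)c1ccccc1.[Br-] | intermediate
11 | (2E,4E,6E)-octa-2,4,6-trienylidene(triphenyl)phosphorane (ylide) | C/C=C/C=C/C=C/[CH-][P+](c1ccccc1)(c1ccccc1)c1ccccc1 | intermediate (not isolated)
12 | (2E,4R,6S,8Z,10E,12E,14E)-2,6-dimethylhexadeca-2,8,10,12,14-pentaene-1,4-diol | OC/C(C)=C/[C@H](O)C[C@@H](C)C/C=C\C=C\C=C\C=C\C | intermediate (not isolated)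
13 | (2E,4R,6S,8E,10E,12E,14E)-2,6-dimethylhexadeca-2,8,10,12,14-pentaene-1,4-diol | OC/C(C)=C/[C@H](O)C[C@@H](C)C/C=C/C=C/C=C/C=C/C | intermediate
14 | (2E,4R,6S,8E,10E,12E,14E)-4-hydroxy-2,6-dimethylhexadeca-2,8,10,12,14-pentaenal | O=C/C(C)=C/[C@H](O)C[C@@H](C)C/C=C/C=C/C=C/C=C/C | intermediate
15 | (2E,4R,6S,8E,10E,12E,14E)-2,6-dimethyl-1-oxohexadeca-2,8,10,12,14-pentaen-4-yl 3-(trifluoromethyl)benzoate | O=C/C(C)=C/[C@H](OC(=O)c1cccc(c1)C(F)(F)F)C[C@@H](C)C/C=C/C=C/C=C/C=C/C | intermediate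
16 | (1S,2S,4aR,6S,8R,8aS)-1,6-dimethyl-2-[(1E,3E)-penta-1,3-dien-1-yl]-8-{[3-(trifluoromethyl)benzoyl]oxy}-1,2,4a,5,6,7,8,8a-octahydronaphthalene-1-carbaldehyde (trans-decalin, 6-methyl axial, 8-aroyloxy equatorial) | C/C=C/C=C/[C@H]1C=C[C@H]2C[C@H](C)C[C@@H](OC(=O)c3cccc(c3)C(F)(F)F)[C@@H]2[C@@]1(C)C=O | intermediate
17 | (1S,2S,4aR,6S,8R,8aS)-1,6-dimethyl-2-[(1E,3E)-penta-1,3-dien-1-yl]-8-{[3-(trifluoromethyl)benzoyl]oxy}-1,2,4a,5,6,7,8,8a-octahydronaphthalene-1-carboxylic acid | C/C=C/C=C/[C@H]1C=C[C@H]2C[C@H](C)C[C@@H](OC(=O)c3cccc(c3)C(F)(F)F)[C@@H]2[C@@]1(C)C(=O)O | intermediate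
18 | (1R,2S,4aR,6R,8aS)-1,6-dimethyl-2-[(1E,3E)-penta-1,3-dien-1-yl]-1,2,4a,5,6,7,8,8a-octahydronaphthalene-1-carboxylic acid | C/C=C/C=C/[C@H]1C=C[C@H]2C[C@H](C)CC[C@@H]2[C@@]1(C)C(=O)O | intermediate
19 | N-(tert-butoxycarbonyl)-O-tert-butyl-L-threonine, Boc-Thr(tBu)-OH | C[C@H]([C@@H](C(=O)O)NC(=O)OC(C)(C)C)OC(C)(C)C | starting material
20 | tert-butyl N-[(2S,3R)-3-tert-butoxy-1-(2,2-dimethyl-4,6-dioxo-1,3-dioxan-5-ylidene)-1-hydroxybutan-2-yl]carbamate | C[C@H]([C@@H](C(O)=C1C(=O)OC(C)(C)OC1=O)NC(=O)OC(C)(C)C)OC(C)(C)C | intermediate (not isolated)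
21 | tert-butyl (2S)-2-[(1R)-1-tert-butoxyethyl]-3-hydroxy-5-oxo-2,5-dihydro-1H-pyrrole-1-carboxylate | C[C@H]([C@H]1C(O)=CC(=O)N1C(=O)OC(C)(C)C)OC(C)(C)C | intermediate
22 | (1R,2S,4aR,6R,8aS)-1,6-dimethyl-2-[(1E,3E)-penta-1,3-dien-1-yl]-1,2,4a,5,6,7,8,8a-octahydronaphthalene-1-carbonyl chloride | C/C=C/C=C/[C@H]1C=C[C@H]2C[C@H](C)CC[C@@H]2[C@@]1(C)C(Cl)=O | intermediate (not isolated)
23 | (2S)-1-(tert-butoxycarbonyl)-2-[(1R)-1-tert-butoxyethyl]-5-oxo-2,5-dihydro-1H-pyrrol-3-yl (1R,2S,4aR,6R,8aS)-1,6-dimethyl-2-[(1E,3E)-penta-1,3-dien-1-yl]-1,2,4a,5,6,7,8,8a-octahydronaphthalene-1-carboxylate | C/C=C/C=C/[C@H]1C=C[C@H]2C[C@H](C)CC[C@@H]2[C@@]1(C)C(=O)OC1=CC(=O)N(C(=O)OC(C)(C)C)[C@H]1[C@@H](C)OC(C)(C)C | intermediate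
24 | tert-butyl (5S)-5-[(1R)-1-tert-butoxyethyl]-3-{[(1R,2S,4aR,6R,8aS)-1,6-dimethyl-2-[(1E,3E)-penta-1,3-dien-1-yl]-1,2,4a,5,6,7,8,8a-octahydronaphthalen-1-yl]carbonyl}-4-hydroxy-2-oxo-2,5-dihydro-1H-pyrrole-1-carboxylate | C/C=C/C=C/[C@H]1C=C[C@H]2C[C@H](C)CC[C@@H]2[C@@]1(C)C(=O)C1=C(O)[C@H]([C@@H](C)OC(C)(C)C)N(C(=O)OC(C)(C)C)C1=O | intermediate
25 | (5S)-3-{[(1R,2S,4aR,6R,8aS)-1,6-dimethyl-2-[(1E,3E)-penta-1,3-dien-1-yl]-1,2,4a,5,6,7,8,8a-octahydronaphthalen-1-yl]carbonyl}-4-hydroxy-5-[(1R)-1-hydroxyethyl]-1,5-dihydro-2H-pyrrol-2-one | C/C=C/C=C/[C@H]1C=C[C@H]2C[C@H](C)CC[C@@H]2[C@@]1(C)C(=O)C1=C(O)[C@H]([C@@H](C)O)NC1=O | target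

## Step count and risks

Total step count: 15. Longest linear sequence: 12 steps (1, 2, 3, 6, 7, 8, 9, 10, 11, 13, 14, 15) from (R)-citronellic acid. The two steps spent on the aroyloxy group (8 and 11) are the price of relaying the methyl centre so that the axial-methyl decalin is the favoured cycloadduct.

The three steps most likely to fail:

Step 1. The ene reaction gives two hydroperoxides of which only the tertiary one lactonises, so the yield is capped near one half, and hydroperoxide handling or incomplete cis-equilibration can lower it further. The fallback is known chemistry, sets out from 1 and comes back at 3. Epoxidation of 1 with m-chloroperbenzoic acid and NaHCO3 gives (3R)-5-(3,3-dimethyloxiran-2-yl)-3-methylpentanoic acid F1. PhSeNa (from PhSeSePh and NaBH4 in EtOH) opens the epoxide at the secondary carbon to (3R)-7-hydroxy-3,7-dimethyl-6-(phenylselanyl)octanoic acid F2. H2O2 gives the selenoxide (3R)-7-hydroxy-3,7-dimethyl-6-(phenylseleninyl)octanoic acid F3, which can only eliminate away from the carbinol carbon and so gives 3 free of its regioisomer. TsOH then closes 3 to 4 as in step 1.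

Step 11. The electron-transfer deoxygenation has to work beside a free acid and two alkene units, and the ring radical must be reduced before it finds another path. The fallback is known chemistry, sets out from 14 and comes back at 18; it replaces the photochemical cleavage by a thermal tin hydride chain on an oxalate. Methyl chlorooxoacetate and pyridine convert 14 into (2E,4R,6S,8E,10E,12E,14E)-2,6-dimethyl-1-oxohexadeca-2,8,10,12,14-pentaen-4-yl methyl oxalate F4. The Me2AlCl-catalysed cycloaddition of step 9 gives (1S,2S,4aR,6S,8R,8aS)-8-[(2-methoxy-2-oxoacetyl)oxy]-1,6-dimethyl-2-[(1E,3E)-penta-1,3-dien-1-yl]-1,2,4a,5,6,7,8,8a-octahydronaphthalene-1-carbaldehyde F5. NaClO2 oxidation as in step 10 gives (1S,2S,4aR,6S,8R,8aS)-8-[(2-methoxy-2-oxoacetyl)oxy]-1,6-dimethyl-2-[(1E,3E)-penta-1,3-dien-1-yl]-1,2,4a,5,6,7,8,8a-octahydronaphthalene-1-carboxylic acid F6. Bu3SnH and AIBN in toluene at 80 °C reduce the methyl oxalyl ester and give 18.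

Step 14. This is the proposed new step; diene E/Z isomerisation under 254 nm light, decarbonylation of the escaped acyl radical, or simple return to the tetramic acid could defeat it. The fallback is the known Lacey–Dieckmann approach, sets out from 18 and comes back at 25. Acid 18 is taken to acid chloride 22 as in step 13 and acylates Meldrum's acid (pyridine, CH2Cl2) to give 5-{hydroxy[(1R,2S,4aR,6R,8aS)-1,6-dimethyl-2-[(1E,3E)-penta-1,3-dien-1-yl]-1,2,4a,5,6,7,8,8a-octahydronaphthalen-1-yl]methylidene}-2,2-dimethyl-1,3-dioxane-4,6-dione F7. Heating F7 with methyl O-tert-butyl-L-threoninate in toluene gives methyl N-{3-[(1R,2S,4aR,6R,8aS)-1,6-dimethyl-2-[(1E,3E)-penta-1,3-dien-1-yl]-1,2,4a,5,6,7,8,8a-octahydronaphthalen-1-yl]-3-oxopropanoyl}-O-tert-butyl-L-threoninate F8. NaOMe in MeOH closes ring C to (5S)-5-[(1R)-1-tert-butoxyethyl]-3-{[(1R,2S,4aR,6R,8aS)-1,6-dimethyl-2-[(1E,3E)-penta-1,3-dien-1-yl]-1,2,4a,5,6,7,8,8a-octahydronaphthalen-1-yl]carbonyl}-4-hydroxy-1,5-dihydro-2H-pyrrol-2-one F9. TFA in CH2Cl2 then gives 25.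

## Further compounds

F1 | step 1 | (3R)-5-(3,3-dimethyloxiran-2-yl)-3-methylpentanoic acid (both epoxide epimers) | C[C@H](CCC1OC1(C)C)CC(=O)O
F2 | step 1 | (3R)-7-hydroxy-3,7-dimethyl-6-(phenylselanyl)octanoic acid | C[C@H](CCC([Se]c1ccccc1)C(C)(C)O)CC(=O)O
F3 | step 1 | (3R)-7-hydroxy-3,7-dimethyl-6-(phenylseleninyl)octanoic acid | C[C@H](CCC([Se](=O)c1ccccc1)C(C)(C)O)CC(=O)O
F4 | step 11 | (2E,4R,6S,8E,10E,12E,14E)-2,6-dimethyl-1-oxohexadeca-2,8,10,12,14-pentaen-4-yl methyl oxalate | O=C/C(C)=C/[C@H](OC(=O)C(=O)OC)C[C@@H](C)C/C=C/C=C/C=C/C=C/C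
F5 | step 11 | (1S,2S,4aR,6S,8R,8aS)-8-[(2-methoxy-2-oxoacetyl)oxy]-1,6-dimethyl-2-[(1E,3E)-penta-1,3-dien-1-yl]-1,2,4a,5,6,7,8,8a-octahydronaphthalene-1-carbaldehyde | C/C=C/C=C/[C@H]1C=C[C@H]2C[C@H](C)C[C@@H](OC(=O)C(=O)OC)[C@@H]2[C@@]1(C)C=O
F6 | step 11 | (1S,2S,4aR,6S,8R,8aS)-8-[(2-methoxy-2-oxoacetyl)oxy]-1,6-dimethyl-2-[(1E,3E)-penta-1,3-dien-1-yl]-1,2,4a,5,6,7,8,8a-octahydronaphthalene-1-carboxylic acid | C/C=C/C=C/[C@H]1C=C[C@H]2C[C@H](C)C[C@@H](OC(=O)C(=O)OC)[C@@H]2[C@@]1(C)C(=O)O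
F7 | step 14 | 5-{hydroxy[(1R,2S,4aR,6R,8aS)-1,6-dimethyl-2-[(1E,3E)-penta-1,3-dien-1-yl]-1,2,4a,5,6,7,8,8a-octahydronaphthalen-1-yl]methylidene}-2,2-dimethyl-1,3-dioxane-4,6-dione | C/C=C/C=C/[C@H]1C=C[C@H]2C[C@H](C)CC[C@@H]2[C@@]1(C)C(O)=C1C(=O)OC(C)(C)OC1=O
F8 | step 14 | methyl N-{3-[(1R,2S,4aR,6R,8aS)-1,6-dimethyl-2-[(1E,3E)-penta-1,3-dien-1-yl]-1,2,4a,5,6,7,8,8a-octahydronaphthalen-1-yl]-3-oxopropanoyl}-O-tert-butyl-L-threoninate | C/C=C/C=C/[C@H]1C=C[C@H]2C[C@H](C)CC[C@@H]2[C@@]1(C)C(=O)CC(=O)N[C@@H]([C@@H](C)OC(C)(C)C)C(=O)OC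
F9 | step 14 | (5S)-5-[(1R)-1-tert-butoxyethyl]-3-{[(1R,2S,4aR,6R,8aS)-1,6-dimethyl-2-[(1E,3E)-penta-1,3-dien-1-yl]-1,2,4a,5,6,7,8,8a-octahydronaphthalen-1-yl]carbonyl}-4-hydroxy-1,5-dihydro-2H-pyrrol-2-one | C/C=C/C=C/[C@H]1C=C[C@H]2C[C@H](C)CC[C@@H]2[C@@]1(C)C(=O)C1=C(O)[C@H]([C@@H](C)OC(C)(C)C)NC1=O
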